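**Retrosynthetic overview**

- Numbering used: tetralone numbering (C1 ketone, C2 and C3 methyl-bearing, C4 aryl-bearing, C4a/C8a ring fusion); ring A is the fused arene, ring B the cyclohexanone ring, ring C the dimethoxyphenyl group.
- Ring B is cut at C1–C8a and C3–C4 in one [3+3] disconnection. One partner is a ring A–C4–ring C benzhydrol brominated at C8a (from 6-bromovanillin and an aryl Grignard reagent). The other is meso cis-2,3-dimethylcyclopropanone, used as its sulfinate adduct (from meso-butane-2,3-diol); it acts as acyl cation at C1 and homoenolate at C3. Its C1–C3 bond is a temporary bond that stores the cis C2/C3 methyls and is cleaved in the same operation.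
- Enabling feature: the free C7 hydroxyl of ring A is para to C4a, so the doubly benzylic C4 ionises to a para-quinone methide. C8a (next to C4a, para to the C6 methoxyl) can carry bromine for lithiation, which decides for ring A against the equally electron-rich ring C.
- Ring order: rings A and C are bought, the three-membered ring is made in step 3, and ring B is formed last (step 5) at the expense of the three-membered ring. Step 5 delivers the target directly, without protecting groups.

Key step: step 5

Remark on the chemistry: 1 and 4 are taken as purchased, and the sense of induction of the chiral phosphoric acid in step 5 cannot be derived from precedent, so the catalyst enantiomer that furnishes 16 is chosen after the first experiment.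

**Route**

Step 1
Reactants: 1 2-bromo-4-hydroxy-5-methoxybenzaldehyde (6-bromovanillin); 2 (3,4-dimethoxyphenyl)magnesium bromide
Product: 3 (2-bromo-4-hydroxy-5-methoxyphenyl)(3,4-dimethoxyphenyl)methanol (racemic)
Conditions: 2 (3 equiv), THF, 0 °C to rt; aq NH4Cl
Reagents that add atoms: none
Why: Grignard 1,2-addition to the aldehyde, in which the first equivalent of 2 is spent on the phenol and the excess adds to the magnesium phenoxide–aldehyde (the usual way to para-hydroxybenzhydrols); the new carbinol centre is formed racemic, which is immaterial because it becomes planar in step 5.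

Step 2
Reactants: 4 meso-butane-2,3-diol
Product: 6 (4R,5S)-4,5-dimethyl-1,3,2-dioxathiolane 2,2-dioxide, via cyclic sulfite 5 (not isolated)
Conditions: SOCl2, CH2Cl2, reflux; then RuCl3·xH2O (cat.), NaIO4, MeCN–H2O, 0 °C
Reagents that add atoms: thionyl chloride, ClS(Cl)=O; sodium periodate, [Na+].[O-][I](=O)(=O)=O
Why: Cyclic sulfite formation followed by ruthenium-catalysed periodate oxidation to the cyclic sulfate, a standard activation of 1,2-diols in which neither C–O bond is touched, so the meso (cis) arrangement of 4 is kept.

Step 3
Reactants: 6 (4R,5S)-4,5-dimethyl-1,3,2-dioxathiolane 2,2-dioxide; 7 methyl phenyl sulfone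
Product: 9 cis-2,3-dimethylcyclopropyl phenyl sulfone, via sulfate monoester 8 (not isolated)
Conditions: 7, n-BuLi (1.05 equiv), THF, −78 °C; 6, −78 to 0 °C; then n-BuLi (1.1 equiv), 0 °C to rt
Reagents that add atoms: none
Why: Double alkylation of a sulfonyl-stabilised carbanion by a 1,2-cyclic sulfate (SN2 opening, second deprotonation, then 3-exo-tet displacement of the sulfate monoester), each C–C bond being formed with inversion, so the cis-dimethyl relationship of the meso sulfate should be carried into the cyclopropane.

Step 4
Reactants: 9 cis-2,3-dimethylcyclopropyl phenyl sulfone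
Product: 11 (2R,3S)-2,3-dimethyl-1-(phenylsulfonyl)cyclopropan-1-ol, via silyl ether 10 (not isolated)
Conditions: n-BuLi, THF, −78 °C; (Me3SiO)2, −78 °C to rt; then 1 M HCl, THF, 0 °C
Reagents that add atoms: bis(trimethylsilyl) peroxide, C[Si](C)(C)OO[Si](C)(C)C
Why: α-Lithiation of the cyclopropyl sulfone and electrophilic oxygen transfer from the bis(silyl) peroxide (the established α-hydroxylation route to 1-sulfonylcyclopropanols, bench-stable cyclopropanone equivalents); the configuration at the carbinol carbon does not matter because it becomes the planar carbonyl carbon of 13.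

Step 5
Reactants: 3 (2-bromo-4-hydroxy-5-methoxyphenyl)(3,4-dimethoxyphenyl)methanol; 11 (2R,3S)-2,3-dimethyl-1-(phenylsulfonyl)cyclopropan-1-ol
Product: 16 schisandrone, via aryllithium 12 (not isolated), via cis-2,3-dimethylcyclopropanone 13 (not isolated), via arylcyclopropanol 14 (not isolated), via para-quinone methide 15 (not isolated)
Conditions: 3, n-BuLi (2.0 equiv) then t-BuLi (2.0 equiv), THF, −78 °C; add 11 pre-treated with n-BuLi (1.0 equiv, THF, −78 °C), −78 to −20 °C; aq NH4Cl, extraction, solvent switch to toluene without purification; then 3,3'-bis(2,4,6-triisopropylphenyl)-1,1'-binaphthyl-2,2'-diyl hydrogen phosphate (10 mol %, enantiomer giving (2S,3S,4R)-16), 4 Å molecular sieves, toluene (high dilution), −20 °C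
Reagents that add atoms: none
Why: Proposed new method: bromine–lithium exchange on the dilithium salt of 3 gives 12, which adds to cyclopropanone 13 (released from the lithium alkoxide of 11 by loss of benzenesulfinate; it is reluctant to enolise, so the cis methyls are safe) and forms C1–C8a without over-addition; after the quench the chiral phosphoric acid dehydrates the para-hydroxybenzhydrol of 14 to quinone methide 15 and, hydrogen-bonded to the quinone methide oxygen and the cyclopropanol OH, lets the strained C1–C3 σ bond attack C4, so that C3–C4 forms while the temporary C1–C3 bond breaks and the C1 carbinol becomes the ketone. The closest known reaction types are additions of organometallic reagents to 1-sulfonylcyclopropanols, acid-mediated ring-opening alkylations of cyclopropanols by tethered oxocarbenium ions (homoenol reactivity) and chiral phosphoric acid-catalysed 1,6-additions to para-quinone methides generated in situ from para-hydroxybenzyl alcohols; their merger in an intramolecular, desymmetrising form is what is new. Ring B closes in a 6-endo-trig sense with respect to the exocyclic C4=C4a bond of 15, the nucleophile being the C1–C3 σ bond attacked from its front side. C2 is carried unchanged from the meso cyclopropanone; C3 should react with retention because C4 is held on the side of the departing C1, so the cis methyls of the three-membered ring become the 2,3-cis methyls; C4 should be set in the compact cyclic transition state in which ring C eclipses the C3–H and not the C3–methyl (3,4-trans); the absolute sense is set by the catalyst, which must choose between the enantiotopic C1–C2 and C1–C3 bonds. The step needs acylation of ring A and not of the equally electron-rich ring C (secured by the bromine at C8a), C- rather than O-alkylation at C4 (the cyclic ether from attack of the cyclopropanol oxygen is a para-hydroxybenzhydryl ether that re-ionises under the same acid, whereas C–C closure is irreversible) and closure faster than protonolysis of the cyclopropanol (secured by the weak acid and the intramolecular electrophile).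

**Compound list**

1 | 2-bromo-4-hydroxy-5-methoxybenzaldehyde (6-bromovanillin) | COc1cc(C=O)c(Br)cc1O | starting material
2 | (3,4-dimethoxyphenyl)magnesium bromide | COc1ccc([Mg]Br)cc1OC | starting material
3 | (2-bromo-4-hydroxy-5-methoxyphenyl)(3,4-dimethoxyphenyl)methanol, racemic | COc1cc(C(O)c2ccc(OC)c(OC)c2)c(Br)cc1O | intermediate
4 | meso-butane-2,3-diol, (2R,3S) | C[C@H](O)[C@@H](C)O | starting material
5 | (4R,5S)-4,5-dimethyl-1,3,2-dioxathiolane 2-oxide (cis, both sulfur epimers) | C[C@@H]1OS(=O)O[C@@H]1C | intermediate (not isolated)
6 | (4R,5S)-4,5-dimethyl-1,3,2-dioxathiolane 2,2-dioxide (cis, meso) | C[C@@H]1OS(=O)(=O)O[C@@H]1C | intermediate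
7 | methyl phenyl sulfone | CS(=O)(=O)c1ccccc1 | starting material
8 | lithium (2R*,3R*)-3-methyl-4-(phenylsulfonyl)butan-2-yl sulfate, racemic | C[C@@H](CS(=O)(=O)c1ccccc1)[C@@H](C)OS(=O)(=O)[O-].[Li+] | intermediate (not isolated)
9 | cis-2,3-dimethylcyclopropyl phenyl sulfone, (2R,3S), meso, sulfonyl drawn anti to the methyls | C[C@@H]1[C@H](C)[C@H]1S(=O)(=O)c1ccccc1 | intermediate
10 | trimethyl{[(2R,3S)-2,3-dimethyl-1-(phenylsulfonyl)cyclopropyl]oxy}silane | C[C@@H]1[C@H](C)[C@@]1(O[Si](C)(C)C)S(=O)(=O)c1ccccc1 | intermediate (not isolated)
11 | (2R,3S)-2,3-dimethyl-1-(phenylsulfonyl)cyclopropan-1-ol (cis-dimethyl, meso) | C[C@@H]1[C@H](C)[C@@]1(O)S(=O)(=O)c1ccccc1 | intermediate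
12 | trilithium salt of 3 lithiated at the bromine-bearing carbon (aryllithium) | [Li]c1cc(O[Li])c(OC)cc1C(O[Li])c1ccc(OC)c(OC)c1 | intermediate (not isolated)
13 | (2R,3S)-2,3-dimethylcyclopropan-1-one (cis, meso) | C[C@@H]1[C@H](C)C1=O | intermediate (not isolated)
14 | 1-{2-[(3,4-dimethoxyphenyl)(hydroxy)methyl]-5-hydroxy-4-methoxyphenyl}-(2R,3S)-2,3-dimethylcyclopropan-1-ol (aryl anti to the methyls, carbinol epimers) | C[C@@H]1[C@H](C)[C@@]1(O)c1cc(O)c(OC)cc1C(O)c1ccc(OC)c(OC)c1 | intermediate (not isolated)
15 | 4-[(3,4-dimethoxyphenyl)methylidene]-5-[(2R,3S)-1-hydroxy-2,3-dimethylcyclopropyl]-2-methoxycyclohexa-2,5-dien-1-one | C[C@@H]1[C@H](C)[C@@]1(O)C1=CC(=O)C(OC)=C/C1=C\c1ccc(OC)c(OC)c1 | intermediate (not isolated)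
16 | schisandrone, (2S,3S,4R)-4-(3,4-dimethoxyphenyl)-7-hydroxy-6-methoxy-2,3-dimethyl-3,4-dihydronaphthalen-1(2H)-one | COc1cc2c(cc1O)C(=O)[C@@H](C)[C@@H](C)[C@@H]2c1ccc(OC)c(OC)c1 | target

**Step count**

Total: 5 steps. Longest linear sequence: 4 steps (steps 2, 3, 4, 5).

**Steps most likely to fail**

1. Step 5 (Proposed new method). What may go wrong:
   - The front-side C–C closure may lose to O-alkylation at C4 that does not funnel on to ring B.
   - It may lose to protonolysis of the cyclopropanol.
   - The catalyst may not tell the two enantiotopic ring bonds apart, giving low enantiomeric purity.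

2. Step 3. What may go wrong: elimination of the secondary sulfate monoester in 8 may compete with the 3-exo-tet closure, or the cyclic sulfate may be opened at both carbons by two sulfonyl carbanions.

   Fallback, setting out from 7 and coming back at 9. The two C–C bonds are made in separate operations with a better leaving group for the ring closure. Lithiated 7 opens commercial cis-2,3-epoxybutane (n-BuLi, BF3·OEt2, THF, −78 °C) with inversion to give (2R*,3R*)-3-methyl-4-(phenylsulfonyl)butan-2-ol F1. Tosylation (TsCl, pyridine) gives (2R*,3R*)-3-methyl-4-(phenylsulfonyl)butan-2-yl 4-methylbenzenesulfonate F2. LiN(SiMe3)2 (THF, 0 °C) then closes the three-membered ring with a second inversion to 9.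

3. Step 4. What may go wrong: the lithiated cyclopropyl sulfone may fragment or be protonated back before oxygen transfer, or the silyl peroxide may transfer silicon instead of oxygen.

   Fallback, setting out from 6 and coming back at 11. The oxygen is brought in with the sulfone instead of being installed afterwards. Benzyloxymethyl phenyl sulfone is deprotonated twice in sequence (n-BuLi, THF, −78 °C to rt) in the presence of 6 and doubly alkylated as in step 3, to give {[(2R,3S)-1-(benzyloxy)-2,3-dimethylcyclopropyl]sulfonyl}benzene F3. Hydrogenolysis of the benzyl ether (H2, Pd/C, EtOAc, rt) gives 11.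

Further compounds
F1 | step 3 | (2R*,3R*)-3-methyl-4-(phenylsulfonyl)butan-2-ol, racemic | C[C@@H](CS(=O)(=O)c1ccccc1)[C@@H](C)O
F2 | step 3 | (2R*,3R*)-3-methyl-4-(phenylsulfonyl)butan-2-yl 4-methylbenzenesulfonate, racemic | C[C@@H](CS(=O)(=O)c1ccccc1)[C@@H](C)OS(=O)(=O)c1ccc(C)cc1
F3 | step 4 | {[(2R,3S)-1-(benzyloxy)-2,3-dimethylcyclopropyl]sulfonyl}benzene | C[C@@H]1[C@H](C)[C@@]1(OCc1ccccc1)S(=O)(=O)c1ccccc1
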